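**Plan**

1. Side chain numbered C1' (CH2 on the quinone ring) to C32'. The retrosynthesis cuts C6'–C7' first, giving a naphthalene-bearing C1'–C6' piece (fragment A) and the C7'–C32' hexaene (fragment B). It then cuts C1'–C2' and C3'–CH3 in A, and C7'–C8', C8'–C9' and C20'–C21' in B.
2. Forward: menadione is masked as its dimethyl ether and chloromethylated, and a carboaluminated pentynyl benzoate is coupled to it (A). Two farnesyl units are joined head to tail to all-E hexaprenol, which is extended on boron by CH2 and then by CH(CH3) (B). A and B are then joined, boron is removed and the quinone is unmasked last. No ring is formed; the naphthalene ring system comes from menadione.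
3. Enabling feature: C6' (a CH2) and C7' (the CH(CH3) stereocentre) lie in the only saturated stretch, C4'–C9', and carry no functional group. Both are therefore brought in as O-bearing carbons of hindered benzoates (like polarity), each is reversed to an α-oxy carbanion, and boron carries C7' onto C6' by a 1,2-shift.
4. The boron left on C6' is the helper; it is taken out in step 14.
5. Stereochemistry: C7' (R) comes from (+)-sparteine-controlled lithiation of ethyl 2,4,6-triisopropylbenzoate (step 12) and is passed on with retention in the joining step. The six E alkenes come from E,E-farnesyl building blocks, a geometry-retaining desulfonylation and a syn-carboalumination.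

Key step: step 13

Remark: (2E,6E)-farnesyl bromide, (2E,6E)-farnesyl acetate, ethyl 2,4,6-triisopropylbenzoate, bis(pinacolboryl)methane and (+)-sparteine are taken as purchasable.

**Route**

Step 1
Reactants: 1 menadione (2-methylnaphthalene-1,4-dione)
Product: 3 1,4-dimethoxy-2-methylnaphthalene, via menadiol 2 (not isolated)
Conditions: Na2S2O4, Bu4NBr, THF/H2O, rt; then KOH, Me2SO4, rt
Reagents that add atoms: dimethyl sulfate COS(=O)(=O)OC
Why: Dithionite reduces the quinone to the air-sensitive hydroquinone 2, which is O-methylated twice in the same flask (reductive Williamson etherification), masking the quinone as a base-stable dimethyl ether.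

Step 2
Reactants: 3 1,4-dimethoxy-2-methylnaphthalene
Product: 4 2-(chloromethyl)-1,4-dimethoxy-3-methylnaphthalene
Conditions: (CH2O)n, 37% HCl, AcOH, rt → 50 °C
Reagents that add atoms: formaldehyde (as paraformaldehyde) C=O; hydrogen chloride Cl
Why: Blanc chloromethylation should attack the only free position of the electron-rich ring (C3, ortho to OMe), and HCl converts the benzylic alcohol to the chloride; this carbon becomes C1'.

Step 3
Reactants: 5 pent-4-yn-1-ol; 6 2,4,6-triisopropylbenzoyl chloride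
Product: 7 pent-4-yn-1-yl 2,4,6-triisopropylbenzoate
Conditions: Et3N, DMAP (cat.), CH2Cl2, 40 °C
Reagents that add atoms: none
Why: DMAP-catalysed acylation of the primary alcohol (nucleophilic acyl substitution) installs the hindered benzoate that later directs α-lithiation at C6' and resists organometallic reagents.

Step 4
Reactants: 7 pent-4-yn-1-yl 2,4,6-triisopropylbenzoate; 4 2-(chloromethyl)-1,4-dimethoxy-3-methylnaphthalene
Product: 9 (4E)-6-(1,4-dimethoxy-3-methylnaphthalen-2-yl)-4-methylhex-4-en-1-yl 2,4,6-triisopropylbenzoate (fragment A), via alkenylalane 8 (not isolated)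
Conditions: Me3Al, Cp2ZrCl2 (cat.), ClCH2CH2Cl, 0 °C → rt; excess Me3Al removed in vacuo; then 4, NiCl2(PPh3)2/n-BuLi (cat.), THF, rt
Reagents that add atoms: trimethylaluminium C[Al](C)C
Why: Negishi zirconium-catalysed syn-carboalumination puts CH3 on the internal and Al on the terminal alkyne carbon, and the (E)-alkenylalane 8 should couple with benzylic chloride 4 under zerovalent nickel catalysis with retention of geometry (the coupling type used for prenylated quinone side chains), the hindered benzoate being inert to Me3Al.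

Step 5
Reactants: 10 (2E,6E)-farnesyl bromide
Product: 11 (2E,6E)-farnesyl phenyl sulfone
Conditions: PhSO2Na, DMF, rt
Reagents that add atoms: sodium benzenesulfinate [Na+].[O-]S(=O)c1ccccc1
Why: SN2 S-alkylation of the sulfinate by the primary allylic bromide should give the allylic sulfone without allylic transposition or loss of E geometry.

Step 6
Reactants: 12 (2E,6E)-farnesyl acetate
Product: 13 (2E,6E,10E)-12-hydroxy-3,7,11-trimethyldodeca-2,6,10-trien-1-yl acetate
Conditions: SeO2 (cat.), t-BuOOH, salicylic acid (cat.), CH2Cl2, 0 °C → rt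
Reagents that add atoms: tert-butyl hydroperoxide CC(C)(C)OO
Why: Catalytic SeO2 allylic oxidation (ene reaction then [2,3]-sigmatropic shift) should hydroxylate the (E)-methyl of the terminal, most electron-rich alkene, the 2,3-alkene being deactivated by the allylic acetate.

Step 7
Reactants: 13 (2E,6E,10E)-12-hydroxy-3,7,11-trimethyldodeca-2,6,10-trien-1-yl acetate
Product: 14 (2E,6E,10E)-12-bromo-3,7,11-trimethyldodeca-2,6,10-trien-1-yl acetate
Conditions: CBr4, PPh3, CH2Cl2, 0 °C
Reagents that add atoms: carbon tetrabromide BrC(Br)(Br)Br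
Why: The Appel reaction converts the primary allylic alcohol to the bromide under neutral conditions that leave the acetate and the E alkenes untouched.

Step 8
Reactants: 11 (2E,6E)-farnesyl phenyl sulfone; 14 (2E,6E,10E)-12-bromo-3,7,11-trimethyldodeca-2,6,10-trien-1-yl acetate
Product: 16 (2E,6E,10E,14E,18E)-3,7,11,15,19,23-hexamethyl-13-(phenylsulfonyl)tetracosa-2,6,10,14,18,22-hexaen-1-yl acetate, via lithiated sulfone 15 (not isolated)
Conditions: 11, n-BuLi, THF/DMPU, −78 °C; then 14, −78 → −20 °C
Reagents that add atoms: none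
Why: Biellmann-type alkylation: the sulfonyl-stabilised allylic carbanion 15 should attack the primary allylic bromide at its α-carbon only (SN2), joining the two C15 units head to tail (the C20'–C21' bond) without touching alkene geometry or the acetate at low temperature.

Step 9
Reactants: 16 (2E,6E,10E,14E,18E)-3,7,11,15,19,23-hexamethyl-13-(phenylsulfonyl)tetracosa-2,6,10,14,18,22-hexaen-1-yl acetate
Product: 18 (2E,6E,10E,14E,18E)-3,7,11,15,19,23-hexamethyltetracosa-2,6,10,14,18,22-hexaen-1-ol (all-E hexaprenol), via sulfonyl alkoxide 17 (not isolated)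
Conditions: LiEt3BH (excess), THF, 0 °C; then PdCl2(dppp) (cat.), 0 °C → rt
Reagents that add atoms: none
Why: LiEt3BH first reduces the acetate to alkoxide 17, which zerovalent palladium cannot ionise, and then delivers hydride to the less substituted terminus of the π-allylpalladium complex formed from the allylic sulfone (palladium-catalysed reductive desulfonylation), which should keep the alkene in place and E.

Step 10
Reactants: 18 all-E hexaprenol
Product: 19 (2E,6E,10E,14E,18E)-1-bromo-3,7,11,15,19,23-hexamethyltetracosa-2,6,10,14,18,22-hexaene (hexaprenyl bromide)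
Conditions: PBr3, pyridine (cat.), Et2O, −10 °C
Reagents that add atoms: phosphorus tribromide BrP(Br)Br
Why: SN2 displacement of the phosphite ester by bromide at low temperature is the standard activation of polyprenols and should keep the 2E geometry.

Step 11
Reactants: 19 hexaprenyl bromide; 20 bis(pinacolboryl)methane
Product: 22 2-[(3E,7E,11E,15E,19E)-4,8,12,16,20,24-hexamethylpentacosa-3,7,11,15,19,23-hexaen-1-yl]-4,4,5,5-tetramethyl-1,3,2-dioxaborolane, via sodium borylmethanide 21 (not isolated)
Conditions: 20, NaOt-Bu, THF, rt; then 19, 0 °C → rt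
Reagents that add atoms: none
Why: Alkoxide-promoted deborylative alkylation: tert-butoxide adds to one boron of 20 and releases the boron-stabilised carbanion 21, which should displace the primary allylic bromide by SN2 to form the C8'–C9' bond.

Step 12
Reactants: 22 homoallylic boronic ester; 23 ethyl 2,4,6-triisopropylbenzoate
Product: 26 2-[(2S,5E,9E,13E,17E,21E)-6,10,14,18,22,26-hexamethylheptacosa-5,9,13,17,21,25-hexaen-2-yl]-4,4,5,5-tetramethyl-1,3,2-dioxaborolane (fragment B), via (R)-lithiated benzoate 24 (not isolated), via boronate complex 25 (not isolated)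
Conditions: 23, s-BuLi, (+)-sparteine, Et2O, −78 °C; then 22, −78 °C; then 35 °C
Reagents that add atoms: none
Why: Lithiation–borylation homologation: s-BuLi/(+)-sparteine removes one enantiotopic α-hydrogen of 23 to give the configurationally stable (R)-carbenoid 24, which adds to boron with retention (25) and then undergoes a 1,2-shift of the homoallyl group with inversion at carbon as the benzoate leaves, so the reagent sets C7' as (S) in 26.

Step 13
Reactants: 9 fragment A; 26 fragment B
Product: 29 2-[(2E,7S,10E,14E,18E,22E,26E)-1-(1,4-dimethoxy-3-methylnaphthalen-2-yl)-3,7,11,15,19,23,27,31-octamethyldotriaconta-2,10,14,18,22,26,30-heptaen-6-yl]-4,4,5,5-tetramethyl-1,3,2-dioxaborolane (both C6 epimers), via lithiated benzoate 27 (not isolated), via boronate complex 28 (not isolated)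
Conditions: 9, s-BuLi, TMEDA, Et2O, −78 °C; then 26, −78 °C; then 40 °C
Reagents that add atoms: none
Why: s-BuLi/TMEDA deprotonates 9 at C6' next to the benzoate oxygen (complex-induced proximity, dipole-stabilised carbanion 27), the carbanion adds to the boron of 26 to give the tetracoordinate boronate 28, and on warming the C7'–B bond migrates to C6' antiperiplanar to the departing 2,4,6-triisopropylbenzoate (1,2-metallate rearrangement), which forms the C6'–C7' bond. The closest known reaction type is the lithiation–borylation homologation of secondary alkyl pinacol boronic esters with α-lithiated primary 2,4,6-triisopropylbenzoates, as used in iterative assembly-line chain growth. No ring is closed. No stereocentre of the target is newly made: the migrating carbon C7' keeps its configuration (the (S)-boronic ester becomes 7'R once boron is gone; in 29 it is labelled 7S only because boron raises the priority of C6'), and the boron-bearing C6' forms as both epimers, which is why achiral TMEDA suffices. The step needs site-selective lithiation at C6' over the ring-bound CH2 (C1') and the aryl methyl group; this is secured by the coordinating benzoate, which makes C6'–H the kinetically most acidic site at −78 °C, and by adding 26 only after lithiation so that s-BuLi never meets the boronic ester.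

Step 14
Reactants: 29 C6'-boronic ester
Product: 31 2-[(2E,7R,10E,14E,18E,22E,26E)-3,7,11,15,19,23,27,31-octamethyldotriaconta-2,10,14,18,22,26,30-heptaen-1-yl]-1,4-dimethoxy-3-methylnaphthalene, via phenylboronate complex 30 (not isolated)
Conditions: PhLi, Et2O, 0 °C; then [Ir(dF(CF3)ppy)2(dtbbpy)]PF6 (cat.), 2,4,6-(i-Pr)3C6H2SH, MeOH/acetone, blue LEDs, rt
Reagents that add atoms: none
Why: Radical protodeboronation of an alkyl pinacol boronic ester: single-electron oxidation of boronate complex 30 by the photoexcited iridium complex releases the secondary C6' radical, which should take hydrogen from the hindered thiol faster than it cyclises (5-exo onto C10'), the thiol being regenerated by reduction and protonation by methanol; both C6' epimers converge and C7' is not involved.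

Step 15
Reactants: 31 dimethoxynaphthalene
Product: 32 2-methyl-3-[(2E,7R,10E,14E,18E,22E,26E)-3,7,11,15,19,23,27,31-octamethyldotriaconta-2,10,14,18,22,26,30-heptaen-1-yl]naphthalene-1,4-dione (target)
Conditions: (NH4)2Ce(NO3)6, MeCN/H2O, 0 °C
Reagents that add atoms: water O
Why: Oxidative demethylation of the 1,4-dimethoxyarene by tetravalent cerium (two one-electron oxidations, water adding to the radical cation) should give the 1,4-quinone without touching the isolated trisubstituted alkenes or C7'.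

**Compound list**

1 | menadione (2-methylnaphthalene-1,4-dione) | CC1=CC(=O)c2ccccc2C1=O | starting material
2 | menadiol (2-methylnaphthalene-1,4-diol) | Cc1cc(O)c2ccccc2c1O | intermediate
3 | 1,4-dimethoxy-2-methylnaphthalene | COc1c(C)cc(OC)c2ccccc12 | intermediate
4 | 2-(chloromethyl)-1,4-dimethoxy-3-methylnaphthalene | COc1c(C)c(CCl)c(OC)c2ccccc12 | intermediate
5 | pent-4-yn-1-ol | C#CCCCO | starting material
6 | 2,4,6-triisopropylbenzoyl chloride | CC(C)c1cc(C(C)C)c(C(=O)Cl)c(C(C)C)c1 | starting material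
7 | pent-4-yn-1-yl 2,4,6-triisopropylbenzoate | C#CCCCOC(=O)c1c(C(C)C)cc(C(C)C)cc1C(C)C | intermediate
8 | (4E)-5-(dimethylalumanyl)-4-methylpent-4-en-1-yl 2,4,6-triisopropylbenzoate | C[Al](C)/C=C(\C)CCCOC(=O)c1c(C(C)C)cc(C(C)C)cc1C(C)C | intermediate
9 | (4E)-6-(1,4-dimethoxy-3-methylnaphthalen-2-yl)-4-methylhex-4-en-1-yl 2,4,6-triisopropylbenzoate (fragment A) | COc1c(C)c(C/C=C(\C)CCCOC(=O)c3c(C(C)C)cc(C(C)C)cc3C(C)C)c(OC)c2ccccc12 | intermediate
10 | (2E,6E)-farnesyl bromide | CC(C)=CCC/C(C)=C/CC/C(C)=C/CBr | starting material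
11 | (2E,6E)-farnesyl phenyl sulfone | CC(C)=CCC/C(C)=C/CC/C(C)=C/CS(=O)(=O)c1ccccc1 | intermediate
12 | (2E,6E)-farnesyl acetate | CC(C)=CCC/C(C)=C/CC/C(C)=C/COC(C)=O | starting material
13 | (2E,6E,10E)-12-hydroxy-3,7,11-trimethyldodeca-2,6,10-trien-1-yl acetate | OC/C(C)=C/CC/C(C)=C/CC/C(C)=C/COC(C)=O | intermediate
14 | (2E,6E,10E)-12-bromo-3,7,11-trimethyldodeca-2,6,10-trien-1-yl acetate | BrC/C(C)=C/CC/C(C)=C/CC/C(C)=C/COC(C)=O | intermediate
15 | α-lithiated (2E,6E)-farnesyl phenyl sulfone | CC(C)=CCC/C(C)=C/CC/C(C)=C/C([Li])S(=O)(=O)c1ccccc1 | intermediate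
16 | (2E,6E,10E,14E,18E)-3,7,11,15,19,23-hexamethyl-13-(phenylsulfonyl)tetracosa-2,6,10,14,18,22-hexaen-1-yl acetate | CC(C)=CCC/C(C)=C/CC/C(C)=C/C(C/C(C)=C/CC/C(C)=C/CC/C(C)=C/COC(C)=O)S(=O)(=O)c1ccccc1 | intermediate
17 | lithium (2E,6E,10E,14E,18E)-3,7,11,15,19,23-hexamethyl-13-(phenylsulfonyl)tetracosa-2,6,10,14,18,22-hexaen-1-olate | CC(C)=CCC/C(C)=C/CC/C(C)=C/C(C/C(C)=C/CC/C(C)=C/CC/C(C)=C/C[O-])S(=O)(=O)c1ccccc1.[Li+] | intermediate
18 | (2E,6E,10E,14E,18E)-3,7,11,15,19,23-hexamethyltetracosa-2,6,10,14,18,22-hexaen-1-ol (all-E hexaprenol) | CC(C)=CCC/C(C)=C/CC/C(C)=C/CC/C(C)=C/CC/C(C)=C/CC/C(C)=C/CO | intermediate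
19 | (2E,6E,10E,14E,18E)-1-bromo-3,7,11,15,19,23-hexamethyltetracosa-2,6,10,14,18,22-hexaene | CC(C)=CCC/C(C)=C/CC/C(C)=C/CC/C(C)=C/CC/C(C)=C/CC/C(C)=C/CBr | intermediate
20 | bis(pinacolboryl)methane | CC1(C)OB(CB2OC(C)(C)C(C)(C)O2)OC1(C)C | starting material
21 | sodium (4,4,5,5-tetramethyl-1,3,2-dioxaborolan-2-yl)methanide | [Na+].[CH2-]B1OC(C)(C)C(C)(C)O1 | intermediate
22 | 2-[(3E,7E,11E,15E,19E)-4,8,12,16,20,24-hexamethylpentacosa-3,7,11,15,19,23-hexaen-1-yl]-4,4,5,5-tetramethyl-1,3,2-dioxaborolane | CC(C)=CCC/C(C)=C/CC/C(C)=C/CC/C(C)=C/CC/C(C)=C/CC/C(C)=C/CCB1OC(C)(C)C(C)(C)O1 | intermediate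
23 | ethyl 2,4,6-triisopropylbenzoate | CCOC(=O)c1c(C(C)C)cc(C(C)C)cc1C(C)C | starting material
24 | (1R)-1-lithioethyl 2,4,6-triisopropylbenzoate | C[C@@H]([Li])OC(=O)c1c(C(C)C)cc(C(C)C)cc1C(C)C | intermediate
25 | lithium boronate complex of 22 with 24 (R at the benzoate-bearing carbon) | CC(C)=CCC/C(C)=C/CC/C(C)=C/CC/C(C)=C/CC/C(C)=C/CC/C(C)=C/CC[B-]1(OC(C)(C)C(C)(C)O1)[C@H](C)OC(=O)c2c(C(C)C)cc(C(C)C)cc2C(C)C.[Li+] | intermediate
26 | 2-[(2S,5E,9E,13E,17E,21E)-6,10,14,18,22,26-hexamethylheptacosa-5,9,13,17,21,25-hexaen-2-yl]-4,4,5,5-tetramethyl-1,3,2-dioxaborolane (fragment B) | CC(C)=CCC/C(C)=C/CC/C(C)=C/CC/C(C)=C/CC/C(C)=C/CC/C(C)=C/CC[C@H](C)B1OC(C)(C)C(C)(C)O1 | intermediate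
27 | (4E)-6-(1,4-dimethoxy-3-methylnaphthalen-2-yl)-1-lithio-4-methylhex-4-en-1-yl 2,4,6-triisopropylbenzoate (racemic at C1) | COc1c(C)c(C/C=C(\C)CCC([Li])OC(=O)c3c(C(C)C)cc(C(C)C)cc3C(C)C)c(OC)c2ccccc12 | intermediate
28 | lithium boronate complex of 26 with 27 | CC(C)=CCC/C(C)=C/CC/C(C)=C/CC/C(C)=C/CC/C(C)=C/CC/C(C)=C/CC[C@H](C)[B-]1(OC(C)(C)C(C)(C)O1)C(CC/C(C)=C/Cc2c(C)c(OC)c3ccccc3c2OC)OC(=O)c4c(C(C)C)cc(C(C)C)cc4C(C)C.[Li+] | intermediate
29 | 2-[(2E,7S,10E,14E,18E,22E,26E)-1-(1,4-dimethoxy-3-methylnaphthalen-2-yl)-3,7,11,15,19,23,27,31-octamethyldotriaconta-2,10,14,18,22,26,30-heptaen-6-yl]-4,4,5,5-tetramethyl-1,3,2-dioxaborolane (both C6 epimers; same spatial arrangement at C7 as 7R in 31 and 32) | CC(C)=CCC/C(C)=C/CC/C(C)=C/CC/C(C)=C/CC/C(C)=C/CC/C(C)=C/CC[C@H](C)C(B1OC(C)(C)C(C)(C)O1)CC/C(C)=C/Cc2c(C)c(OC)c3ccccc3c2OC | intermediate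
30 | lithium phenylboronate complex of 29 | CC(C)=CCC/C(C)=C/CC/C(C)=C/CC/C(C)=C/CC/C(C)=C/CC/C(C)=C/CC[C@H](C)C([B-]1(c4ccccc4)OC(C)(C)C(C)(C)O1)CC/C(C)=C/Cc2c(C)c(OC)c3ccccc3c2OC.[Li+] | intermediate
31 | 2-[(2E,7R,10E,14E,18E,22E,26E)-3,7,11,15,19,23,27,31-octamethyldotriaconta-2,10,14,18,22,26,30-heptaen-1-yl]-1,4-dimethoxy-3-methylnaphthalene | CC(C)=CCC/C(C)=C/CC/C(C)=C/CC/C(C)=C/CC/C(C)=C/CC/C(C)=C/CC[C@H](C)CCC/C(C)=C/Cc1c(C)c(OC)c2ccccc2c1OC | intermediate
32 | 2-methyl-3-[(2E,7R,10E,14E,18E,22E,26E)-3,7,11,15,19,23,27,31-octamethyldotriaconta-2,10,14,18,22,26,30-heptaen-1-yl]naphthalene-1,4-dione | CC(C)=CCC/C(C)=C/CC/C(C)=C/CC/C(C)=C/CC/C(C)=C/CC/C(C)=C/CC[C@H](C)CCC/C(C)=C/CC1=C(C)C(=O)c2ccccc2C1=O | target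

**Count and risks**

Total step count: 15. Longest linear sequence: 10 steps (from 12 through steps 6–15).

Steps most likely to fail:

1. Step 13. The lithiation may not be site-selective: the ring-bound CH2 (C1'), flanked by the arene and the C2'=C3' alkene, can compete with C6' for the base, and boronate formation with the hindered secondary boronic ester may be slower than carbenoid decay. Fallback (sets out from 22 and 9, comes back at 31; steps 13 and 14 are then not needed): the union is made by a stereoinvertive copper-catalysed Kumada-type alkyl–alkyl coupling.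
   - 22 is homologated as in step 12 but with (−)-sparteine to the (R)-boronic ester F1.
   - F1 is oxidised with retention (NaBO3·4H2O, THF/H2O) to the (R)-heptacosahexaen-2-ol F2, which is converted (TsCl, pyridine) to the (R)-tosylate F3.
   - 9 is cleaved with LiAlH4 (THF, reflux) to the fragment A alcohol F4, which is taken to the bromide F5 (CBr4, PPh3) and then to the Grignard reagent F6 (Mg, THF).
   - F6 and F3 are coupled with CuI/TMEDA/LiOMe in THF at 0 °C. This SN2 displacement with inversion at C7' should give 31 directly.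

2. Step 14. The C6' radical stands in a hex-5-enyl relationship to the C10'=C11' alkene, so 5-exo cyclisation can compete with hydrogen transfer, and thiyl radicals can scramble E/Z geometry of the trisubstituted alkenes by reversible addition. Fallback (sets out from 29, comes back at 31): boron is removed by polar steps only.
   - Oxidation (NaBO3·4H2O, THF/H2O) gives the C6' alcohol F7.
   - Mesylation (MsCl, Et3N, CH2Cl2) gives the C6' mesylate F8.
   - Hydride displacement with LiEt3BH (THF, reflux) gives 31.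

3. Step 4. Complexation of Me3Al by the ester may slow the carboalumination or erode its regioselectivity, and residual Me3Al may transfer methyl to the benzylic chloride in the nickel step. Fallback (sets out from 5, uses 6 and 4, comes back at 9): the polarity of the coupling is reversed.
   - Carboalumination of 5 as its aluminium alkoxide (Me3Al, Cp2ZrCl2 cat.) with I2 quench gives (E)-5-iodo-4-methylpent-4-en-1-ol F9.
   - Acylation with 6 (Et3N, DMAP) gives the vinyl iodide benzoate F10.
   - Zinc insertion into 4 (Zn, LiCl, THF) gives the benzylic zinc chloride F11.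
   - Negishi coupling of F11 with F10 (Pd(PPh3)4, THF) gives 9 with retention of the E geometry.

**Further compounds**

F1 | step 13 | 2-[(2R,5E,9E,13E,17E,21E)-6,10,14,18,22,26-hexamethylheptacosa-5,9,13,17,21,25-hexaen-2-yl]-4,4,5,5-tetramethyl-1,3,2-dioxaborolane | CC(C)=CCC/C(C)=C/CC/C(C)=C/CC/C(C)=C/CC/C(C)=C/CC/C(C)=C/CC[C@@H](C)B1OC(C)(C)C(C)(C)O1
F2 | step 13 | (2R,5E,9E,13E,17E,21E)-6,10,14,18,22,26-hexamethylheptacosa-5,9,13,17,21,25-hexaen-2-ol | CC(C)=CCC/C(C)=C/CC/C(C)=C/CC/C(C)=C/CC/C(C)=C/CC/C(C)=C/CC[C@@H](C)O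
F3 | step 13 | (2R,5E,9E,13E,17E,21E)-6,10,14,18,22,26-hexamethylheptacosa-5,9,13,17,21,25-hexaen-2-yl 4-methylbenzenesulfonate | CC(C)=CCC/C(C)=C/CC/C(C)=C/CC/C(C)=C/CC/C(C)=C/CC/C(C)=C/CC[C@@H](C)OS(=O)(=O)c1ccc(C)cc1
F4 | step 13 | (4E)-6-(1,4-dimethoxy-3-methylnaphthalen-2-yl)-4-methylhex-4-en-1-ol | COc1c(C)c(C/C=C(\C)CCCO)c(OC)c2ccccc12
F5 | step 13 | 2-[(2E)-6-bromo-3-methylhex-2-en-1-yl]-1,4-dimethoxy-3-methylnaphthalene | COc1c(C)c(C/C=C(\C)CCCBr)c(OC)c2ccccc12
F6 | step 13 | [(4E)-6-(1,4-dimethoxy-3-methylnaphthalen-2-yl)-4-methylhex-4-en-1-yl]magnesium bromide | COc1c(C)c(C/C=C(\C)CCC[Mg]Br)c(OC)c2ccccc12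
F7 | step 14 | (2E,7S,10E,14E,18E,22E,26E)-1-(1,4-dimethoxy-3-methylnaphthalen-2-yl)-3,7,11,15,19,23,27,31-octamethyldotriaconta-2,10,14,18,22,26,30-heptaen-6-ol (both C6 epimers) | CC(C)=CCC/C(C)=C/CC/C(C)=C/CC/C(C)=C/CC/C(C)=C/CC/C(C)=C/CC[C@H](C)C(O)CC/C(C)=C/Cc1c(C)c(OC)c2ccccc2c1OC
F8 | step 14 | (2E,7S,10E,14E,18E,22E,26E)-1-(1,4-dimethoxy-3-methylnaphthalen-2-yl)-3,7,11,15,19,23,27,31-octamethyldotriaconta-2,10,14,18,22,26,30-heptaen-6-yl methanesulfonate (both C6 epimers) | CC(C)=CCC/C(C)=C/CC/C(C)=C/CC/C(C)=C/CC/C(C)=C/CC/C(C)=C/CC[C@H](C)C(OS(C)(=O)=O)CC/C(C)=C/Cc1c(C)c(OC)c2ccccc2c1OC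
F9 | step 4 | (4E)-5-iodo-4-methylpent-4-en-1-ol | OCCC/C(C)=C/I
F10 | step 4 | (4E)-5-iodo-4-methylpent-4-en-1-yl 2,4,6-triisopropylbenzoate | CC(C)c1cc(C(C)C)c(C(=O)OCCC/C(C)=C/I)c(C(C)C)c1
F11 | step 4 | [(1,4-dimethoxy-3-methylnaphthalen-2-yl)methyl]zinc chloride | COc1c(C)c(C[Zn]Cl)c(OC)c2ccccc12
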